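**Plan**
Retrosynthesis: the two angelate C–O bonds and the C11=C12 alkene (from a C11 carbinol) are cut first. C7–C11 (acetone aldol) and C9–O (enol ether oxidation) follow, which leaves a cis-decalin 3-ol-8-one.
Enabling feature: ring A (C1, C2, C3, C4, C5, C10) carries its oxygen on C3, and only the methyl-bearing C4 separates C3 from the quaternary C5. Cutting C4–C5 and joining C5 to C3 contracts ring A to a cyclopentanol with an exocyclic CH(OMs)CH3. That ring is the cyclopentanone ring of the hydrogenated Hajos–Parrish ketone, whose second carbonyl is already C8.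
Forward: ring B and a five-membered precursor of ring A come with the starting material, and hydrogenation makes the cis fusion. Wittig reaction, dihydroxylation and mesylation build the C4–C15 handle, and a semipinacol 1,2-shift of C5 enlarges the five-membered ring to ring A. Ring B is functionalised last (C9–O, C7–C11, esters, alkene).
Stereochemistry: C5 comes from the (S)-ketone and C10 from cis hydrogenation. C4 comes from the (Z)-alkene, syn-dihydroxylation and inversion, backed by its equatorial preference. C3 is set by dissolving-metal reduction. C9 and C7 are set by attack on the convex β face, and both end equatorial. The Z esters come from angelic acid.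

Key step: step 6

Remark on numbering: eremophilane numbers are used throughout. Ring A is C1, C2, C3, C4, C5, C10 and ring B is C5 to C10. C14 is the methyl on C5, C15 the methyl on C4, and C11 to C13 the three-carbon unit on C7. In compounds 1 to 8 the five-membered ring is C3, C2, C1, C10, C5. β is the face of C14.
Remark on the structure: the SMILES is read as (3R,4R,5R,7R,9R,10S). This means 4β,5β-dimethyl, 10β-H (cis-decalin), 3α- and 9β-angeloyloxy and 7β-isopropenyl. All four ring substituents are equatorial in the chair–chair conformer that has C14 axial on ring A.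

**Step 1**
Reactants: 1 (7aS)-7a-methyl-2,3,7,7a-tetrahydro-1H-indene-1,5(6H)-dione (Hajos–Parrish ketone)
Product: 2 cis-fused dione (3aR,7aS)-7a-methyloctahydro-1H-indene-1,5-dione (H-10 β)
Conditions: H2 (1 atm), Pd/C, EtOAc, rt
Reagents that add atoms: none
Why: Heterogeneous catalytic hydrogenation of the enone C=C; 7a-methylhydrindenones of this kind take up hydrogen on Pd syn to the angular methyl, so H-10 should end β (cis fusion) while both ketones survive.

**Step 2**
Reactants: 2 cis-fused dione
Product: 3 keto ketal (C8 ethylene ketal of 2 with the C3 ketone free)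
Conditions: HOCH2CH2OH (1.1 equiv), p-TsOH (cat.), benzene, reflux, Dean–Stark trap
Reagents that add atoms: ethylene glycol, OCCO
Why: Acid-catalysed ketalisation is sterically selective, since the cyclohexanone C8 reacts while the cyclopentanone C3 next to quaternary C5 stays free, and neither C5 nor C10 is an epimerisable α-centre.

**Step 3**
Reactants: 3 keto ketal; 4 ethyltriphenylphosphonium bromide
Product: 5 (Z)-ethylidene ketal (C3=C4 with C15 syn to C5)
Conditions: KOt-Bu, THF, reflux
Reagents that add atoms: ethyltriphenylphosphonium bromide, CC[P+](c1ccccc1)(c1ccccc1)c1ccccc1.[Br-]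
Why: Wittig olefination with a non-stabilised ylide; as with 17-oxo steroids and other 1-hydrindanones flanked by a quaternary carbon the (Z)-alkene should form, and the ketal is inert to base.

**Step 4**
Reactants: 5 (Z)-ethylidene ketal
Product: 6 diol (3β-hydroxy and (4R)-hydroxy; 1-hydroxyethyl group on the α side of C3)
Conditions: OsO4 (cat.), N-methylmorpholine N-oxide, acetone/H2O, rt
Reagents that add atoms: N-methylmorpholine N-oxide, C[N+]1([O-])CCOCC1; water, O
Why: Upjohn dihydroxylation; syn addition to the (Z)-alkene fixes the C3/C4 relation, and OsO4 should take the convex β face because in the ketal-locked conformer C3 is axial on ring B and the α face of the alkene lies under axial H-7 and H-9, giving 3β-OH and (4R).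

**Step 5**
Reactants: 6 diol
Product: 7 hydroxy mesylate ((4R)-mesylate with the tertiary 3β-OH free)
Conditions: MsCl, Et3N, CH2Cl2, −10 °C
Reagents that add atoms: methanesulfonyl chloride, CS(=O)(=O)Cl
Why: Sulfonylation is selective for the secondary C4–OH because the tertiary C3–OH is too hindered, and the C4 configuration is untouched.

**Step 6**
Reactants: 7 hydroxy mesylate
Product: 9 ring-expanded keto ketal (4β,5β-dimethyl-10βH-decalin-3,8-dione 8-ethylene ketal), via aluminium alkoxide 8 (not isolated)
Conditions: Et2AlCl (2 equiv), CH2Cl2, −78 → −20 °C; aq. potassium sodium tartrate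
Reagents that add atoms: none
Why: Et2AlCl first deprotonates the tertiary C3–OH (alkoxide 8) and aluminium then pulls on the C4 mesylate, so the C3–C5 σ-bond standing anti-periplanar to C4–O shifts from C3 to C4 while C3–O becomes the ketone. This is the organoaluminium-promoted semipinacol rearrangement of a 2-sulfonyloxy alcohol in its ring-enlarging form (1-(1-sulfonyloxyethyl)cycloalkanol to 2-methylcycloalkanone), a well-precedented reaction type. No ring is closed by cyclisation: the cyclopentane C3–C2–C1–C10–C5 takes C4 in between C3 and C5 by a suprafacial 1,2-shift and so becomes the six-membered ring A, ring B being untouched. C4 is the only new stereocentre: it forms with inversion at the mesylate carbon, so the (4R) carbinol from the (Z)-alkene and syn-dihydroxylation becomes the 4β-methyl centre cis to C14, and C5 migrates with retention. The step needs migration of C5 rather than C2 and no epoxide closure: C5 is the better (tertiary alkyl) migrating group, its shift releases the strain of a bond between two fully substituted carbons and of the cyclopentane, only the rotamer with C5 anti to the mesylate puts the hydrogen of C4 (not CH3 or OMs) into the crowded sector between C2 and C5, and the covalent Al–O bond makes the oxygen a poor nucleophile for epoxide formation. C4 is α to the new ketone and the 4β-methyl is equatorial in the conformer locked by the ketal (a 4α-methyl would be syn-axial to C9), so material from the minor face in step 4 can be brought to 9 with DBU.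

**Step 7**
Reactants: 9 ring-expanded keto ketal
Product: 11 hydroxy ketone (3α-hydroxy-4β,5β-dimethyl-10βH-decalin-8-one), via hydroxy ketal 10 (not isolated)
Conditions: Li, NH3(l)/THF, t-BuOH, −78 °C; NH4Cl; then 1 M HCl, THF, rt
Reagents that add atoms: water, O
Why: Dissolving-metal ketone reduction gives the thermodynamically preferred equatorial 3α-alcohol (trans to C15), which hydrides would not give because C14 is syn-axial to the β-axial trajectory at C3, and aqueous acid then hydrolyses the dioxolane.

**Step 8**
Reactants: 11 hydroxy ketone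
Product: 12 bis-silyl compound (3α-triethylsilyloxy Δ8(9) triethylsilyl enol ether)
Conditions: TESOTf (2.5 equiv), Et3N, CH2Cl2, 0 °C → rt
Reagents that add atoms: triethylsilyl triflate, CC[Si](CC)(CC)OS(=O)(=O)C(F)(F)F
Why: Silyl triflate/amine soft enolisation under equilibrating conditions, with silylation of O-3; cis-fused 2-decalones such as A/B-cis 3-oxo steroids enolise towards the ring fusion, because flattening C9 removes two of the three gauche interactions of the cis-decalin (C9/C2 and C9/C4) and flattening C7 only one, so the Δ8(9) isomer should prevail.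

**Step 9**
Reactants: 12 bis-silyl compound
Product: 13 3α,9β-bis(triethylsilyloxy) ketone
Conditions: mCPBA, CH2Cl2, −20 °C
Reagents that add atoms: 3-chloroperoxybenzoic acid, O=C(OO)c1cccc(Cl)c1
Why: Rubottom oxidation; the peracid attacks the only alkene on the convex β face (the α face of C9 is covered by the axial C4–C5 bond), and silyl migration gives the 9β (equatorial) silyloxy ketone, which is also the stable epimer.

**Step 10**
Reactants: 13 3α,9β-bis(triethylsilyloxy) ketone; 14 acetone
Product: 17 aldol (7β-(2-hydroxypropan-2-yl) derivative of 13), via lithium enolate 15 (not isolated), via chlorozinc enolate 16 (not isolated)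
Conditions: LiN(i-Pr)2, THF, −78 °C; ZnCl2; acetone, −78 → −40 °C; aq. NH4Cl
Reagents that add atoms: acetone, CC(C)=O
Why: Kinetic deprotonation at the only α-methylene (C7) followed by zinc-enolate aldol addition; acetone arrives from the convex β face and the bulky group ends equatorial (7β), which is also the stable epimer.

**Step 11**
Reactants: 17 aldol
Product: 18 triol (3α,9β,11-trihydroxy-10βH-eremophilan-8-one)
Conditions: HF·pyridine, THF/pyridine, 0 °C
Reagents that add atoms: none
Why: Fluoride-driven cleavage of both triethylsilyl ethers under buffered, non-basic conditions that should spare the aldol unit and the α-ketol.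

**Step 12**
Reactants: 18 triol; 19 angelic acid ((Z)-2-methylbut-2-enoic acid)
Product: 20 bis-angelate carbinol (3α,9β-bis(angeloyloxy)-11-hydroxy-10βH-eremophilan-8-one)
Conditions: 19 (2.5 equiv), 2,4,6-Cl3C6H2COCl, Et3N, toluene, rt; then 18, 60 °C
Reagents that add atoms: angelic acid, C/C=C(/C)C(=O)O
Why: Yamaguchi-type mixed-anhydride esterification without a nucleophilic catalyst, the usual way to transfer the angeloyl group without Z to E isomerisation; both equatorial secondary alcohols are acylated and the tertiary C11–OH is not.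

**Step 13**
Reactants: 20 bis-angelate carbinol
Product: 22 target (3R,4R,5R,7R,9R,10S)-3,9-bis(angeloyloxy)eremophil-11-en-8-one, via chlorosulfite 21 (not isolated)
Conditions: SOCl2, pyridine, −10 → 0 °C
Reagents that add atoms: none
Why: E2 dehydration of the tertiary chlorosulfite; a methyl hydrogen can always stand anti to the leaving group, whereas H-7 can do so only in the rotamer with both methyls gauche to C6 and C8, so the isopropenyl isomer should prevail over the conjugated one, C7 is untouched, and placing this step last keeps the β,γ-unsaturated ketone away from base and heat.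

**Compound list**
1 | (7aS)-7a-methyl-2,3,7,7a-tetrahydro-1H-indene-1,5(6H)-dione (Hajos–Parrish ketone) | C1C[C@@]2(C)C(CCC2=O)=CC1=O | starting material
2 | cis-fused dione, (3aR,7aS)-7a-methyloctahydro-1H-indene-1,5-dione | C1C[C@@]2(C)[C@H](CCC2=O)CC1=O | intermediate
3 | keto ketal (C8 ethylene ketal of 2) | C1C[C@@]2(C)[C@H](CCC2=O)CC13OCCO3 | intermediate
4 | ethyltriphenylphosphonium bromide | CC[P+](c1ccccc1)(c1ccccc1)c1ccccc1.[Br-] | starting material
5 | (Z)-ethylidene ketal (C15 syn to C5) | C1C[C@@]2(C)[C@H](CC/C2=C/C)CC13OCCO3 | intermediate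
6 | diol (3β-OH, (4R)-OH) | C1C[C@@]2(C)[C@H](CC[C@@]2(O)[C@@H](C)O)CC13OCCO3 | intermediate
7 | hydroxy mesylate (3β-OH, (4R)-OMs) | C1C[C@@]2(C)[C@H](CC[C@@]2(O)[C@@H](C)OS(C)(=O)=O)CC13OCCO3 | intermediate
8 | chloro(ethyl)aluminium alkoxide of 7 | C1C[C@@]2(C)[C@H](CC[C@@]2(O[Al](Cl)CC)[C@@H](C)OS(C)(=O)=O)CC13OCCO3 | intermediate
9 | ring-expanded keto ketal (4β,5β-dimethyl-10βH-decalin-3,8-dione 8-ethylene ketal) | C1C[C@@]2(C)[C@H](CCC(=O)[C@@H]2C)CC13OCCO3 | intermediate
10 | hydroxy ketal (3α-OH) | C1C[C@@]2(C)[C@H](CC[C@@H](O)[C@@H]2C)CC13OCCO3 | intermediate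
11 | hydroxy ketone (3α-hydroxy-4β,5β-dimethyl-10βH-decalin-8-one) | C1C[C@@]2(C)[C@H](CC[C@@H](O)[C@@H]2C)CC1=O | intermediate
12 | 3α-triethylsilyloxy Δ8(9) triethylsilyl enol ether | C1C[C@@]2(C)[C@H](CC[C@@H](O[Si](CC)(CC)CC)[C@@H]2C)C=C1O[Si](CC)(CC)CC | intermediate
13 | 3α,9β-bis(triethylsilyloxy) ketone | C1C[C@@]2(C)[C@H](CC[C@@H](O[Si](CC)(CC)CC)[C@@H]2C)[C@@H](O[Si](CC)(CC)CC)C1=O | intermediate
14 | acetone | CC(C)=O | starting material
15 | lithium Δ7(8) enolate of 13 | [Li]OC1=CC[C@@]2(C)[C@H](CC[C@@H](O[Si](CC)(CC)CC)[C@@H]2C)[C@H]1O[Si](CC)(CC)CC | intermediate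
16 | chlorozinc Δ7(8) enolate of 13 | Cl[Zn]OC1=CC[C@@]2(C)[C@H](CC[C@@H](O[Si](CC)(CC)CC)[C@@H]2C)[C@H]1O[Si](CC)(CC)CC | intermediate
17 | aldol (7β-(2-hydroxypropan-2-yl)-3α,9β-bis(triethylsilyloxy) ketone) | CC(C)(O)[C@H]1C[C@@]2(C)[C@H](CC[C@@H](O[Si](CC)(CC)CC)[C@@H]2C)[C@@H](O[Si](CC)(CC)CC)C1=O | intermediate
18 | triol (3α,9β,11-trihydroxy-10βH-eremophilan-8-one) | CC(C)(O)[C@H]1C[C@@]2(C)[C@H](CC[C@@H](O)[C@@H]2C)[C@@H](O)C1=O | intermediate
19 | angelic acid | C/C=C(/C)C(=O)O | starting material
20 | bis-angelate carbinol | CC(C)(O)[C@H]1C[C@@]2(C)[C@H](CC[C@@H](OC(=O)/C(C)=C\C)[C@@H]2C)[C@@H](OC(=O)/C(C)=C\C)C1=O | intermediate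
21 | C11 chlorosulfite of 20 | ClS(=O)OC(C)(C)[C@H]1C[C@@]2(C)[C@H](CC[C@@H](OC(=O)/C(C)=C\C)[C@@H]2C)[C@@H](OC(=O)/C(C)=C\C)C1=O | intermediate
22 | (3R,4R,5R,7R,9R,10S)-3,9-bis(angeloyloxy)eremophil-11-en-8-one | C=C(C)[C@H]1C[C@@]2(C)[C@H](CC[C@@H](OC(=O)/C(C)=C\C)[C@@H]2C)[C@@H](OC(=O)/C(C)=C\C)C1=O | target

Total step count: 13. Longest linear sequence: 13 steps (from 1).

**Steps most likely to fail**

Step 6. The methylene carbon C2 may migrate in place of the quaternary C5, or the alkoxide may close onto C4 to give the epoxide.

Step 8. Enolisation may be poorly regioselective between C9 and C7. The fallback sets out from 11 and comes back at 18. It reverses the order of the two α-functionalisations and relies on kinetic rather than thermodynamic enolisation.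
- 11 is silylated at O-3 only (TESCl, imidazole, DMF) to the mono-silyl ether F1.
- LiN(i-Pr)2 at −78 °C removes the less hindered proton at C7, since C9 is flanked by the branched C10. ZnCl2 and acetone then give the C7 aldol F2.
- TESOTf and 2,6-lutidine cap the tertiary alcohol to give the bis-silyl ether F3.
- C9 is now the only α-methylene. LiN(i-Pr)2 followed by 2-(phenylsulfonyl)-3-phenyloxaziridine hydroxylates it from the convex face to the 9β-hydroxy ketone F4.
- HF·pyridine returns triol 18.

Step 13. H-7 may be lost instead of a methyl hydrogen, or the new double bond may drift into conjugation with the ketone. The fallback sets out from 13 and comes back at 22. It introduces the isopropenyl group directly, with no carbinol to dehydrate. Palladium-catalysed α-alkenylation of 13 uses 2-bromopropene, Pd2(dba)3, P(t-Bu)3 and LiN(SiMe3)2 in toluene. A cold acetic acid quench protonates the dienolate at C7 and should give the 7β-isopropenyl bis-silyl ether F5. HF·pyridine then frees the diol F6. The mixed anhydride of step 12, used at room temperature, converts F6 into 22.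

**Further compounds**
F1 | step 8 | 3α-triethylsilyloxy-4β,5β-dimethyl-10βH-decalin-8-one | C1C[C@@]2(C)[C@H](CC[C@@H](O[Si](CC)(CC)CC)[C@@H]2C)CC1=O
F2 | step 8 | 7β-(2-hydroxypropan-2-yl) derivative of F1 | CC(C)(O)[C@H]1C[C@@]2(C)[C@H](CC[C@@H](O[Si](CC)(CC)CC)[C@@H]2C)CC1=O
F3 | step 8 | 3α,11-bis(triethylsilyloxy) ketone | CC(C)(O[Si](CC)(CC)CC)[C@H]1C[C@@]2(C)[C@H](CC[C@@H](O[Si](CC)(CC)CC)[C@@H]2C)CC1=O
F4 | step 8 | 9β-hydroxy-3α,11-bis(triethylsilyloxy) ketone | CC(C)(O[Si](CC)(CC)CC)[C@H]1C[C@@]2(C)[C@H](CC[C@@H](O[Si](CC)(CC)CC)[C@@H]2C)[C@@H](O)C1=O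
F5 | step 13 | 7β-isopropenyl-3α,9β-bis(triethylsilyloxy) ketone | C=C(C)[C@H]1C[C@@]2(C)[C@H](CC[C@@H](O[Si](CC)(CC)CC)[C@@H]2C)[C@@H](O[Si](CC)(CC)CC)C1=O
F6 | step 13 | 3α,9β-dihydroxy-10βH-eremophil-11-en-8-one | C=C(C)[C@H]1C[C@@]2(C)[C@H](CC[C@@H](O)[C@@H]2C)[C@@H](O)C1=O
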